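Ring C of the upper flavan is opened at O1–C8a and C3–C4. The route exploits that C4 sits between ring A (C4a) and ring D (C6 of the afzelechin unit) with C8a ortho to it: ring A carrying a C4 ketone and a C8a fluorine is a 1,3-bis-electrophile. In one pot it meets the β-oxido organolithium of an (R)-bromohydrin (ring B with O1–C2–C3): C3–Li adds to the C4 carbonyl, then the C2 alkoxide closes ring C by SNAr at C8a. Dehydration gives a flav-3-ene; hydroboration, steered by C2 alone, sets 3-OH and 4-H all-trans, and hydrogenolysis unveils the target.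

Key step: step 5

Assumption: (+)-afzelechin (2R,3S) is bought as a catalogue natural product; the C3 oxygen of the upper unit is brought in after the key step (C4 is carried as a ketone, then as an alkene).

Step 1
Reactants: 1 (+)-afzelechin
Product: 2 (2R,3S)-3,5,7-tris(benzyloxy)-2-[4-(benzyloxy)phenyl]chromane
Conditions: BnBr (4.5 equiv), NaH (4.5 equiv, added last in portions), DMF, −10 °C → rt
Reagents that add atoms: benzyl bromide BrCc1ccccc1
Why: Williamson etherification of the three phenols and the C3 alcohol; phenoxides are benzylated as they form and no stereocentre is touched.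

Step 2
Reactants: 2 (2R,3S)-3,5,7-tris(benzyloxy)-2-[4-(benzyloxy)phenyl]chromane
Product: 3 (2R,3S)-3,5,7-tris(benzyloxy)-2-[4-(benzyloxy)phenyl]-8-bromochromane
Conditions: NBS (1.0 equiv), CH2Cl2, −78 → 0 °C
Reagents that add atoms: N-bromosuccinimide O=C1CCC(=O)N1Br
Why: Electrophilic aromatic bromination should go first to C8 of the 5,7-dialkoxylated ring, so bromine blocks C8 and leaves C6 as the only open nucleophilic position.

Step 3
Reactants: 3 (2R,3S)-3,5,7-tris(benzyloxy)-2-[4-(benzyloxy)phenyl]-8-bromochromane; 4 4-(benzyloxy)-2-fluorobenzoic acid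
Product: 6 [4-(benzyloxy)-2-fluorophenyl][(2R,3S)-3,5,7-tris(benzyloxy)-2-[4-(benzyloxy)phenyl]-8-bromochroman-6-yl]methanone, via mixed trifluoroacetic anhydride 5 (not isolated)
Conditions: 4, TFAA, CH2Cl2, 0 °C; then 3, cat. 85% H3PO4, 0 °C → rt
Reagents that add atoms: none
Why: Friedel–Crafts acylation by the mixed anhydride (TFAA method) at C6, the only free position of the phloroglucinol-type ring, joins the future C4 (as C=O) to ring D.

Step 4
Reactants: 7 2-bromo-1-[4-(benzyloxy)phenyl]ethanone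
Product: 8 (R)-2-bromo-1-[4-(benzyloxy)phenyl]ethanol
Conditions: (R)-Me-CBS (10 mol%), BH3·SMe2, THF, −20 °C; MeOH, then aqueous work-up
Reagents that add atoms: none
Why: Corey–Bakshi–Shibata reduction; the (R)-oxazaborolidine delivers hydride to the ketone face that gives the (R)-bromohydrin (aryl as the large group), which sets the future C2.

Step 5
Reactants: 8 (R)-2-bromo-1-[4-(benzyloxy)phenyl]ethanol; 6 [4-(benzyloxy)-2-fluorophenyl][(2R,3S)-3,5,7-tris(benzyloxy)-2-[4-(benzyloxy)phenyl]-8-bromochroman-6-yl]methanone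
Product: 11 (2S,4RS)-7-(benzyloxy)-2-[4-(benzyloxy)phenyl]-4-[(2R,3S)-3,5,7-tris(benzyloxy)-2-[4-(benzyloxy)phenyl]-8-bromochroman-6-yl]chroman-4-ol, via β-oxido organolithium 9 (not isolated), via acyclic dilithium diolate 10 (not isolated)
Conditions: 8 (1.3 equiv), n-BuLi, THF, −78 °C; lithium naphthalenide (2 equiv per 8), −78 °C; 6, −78 → −40 °C; then t-BuOK, DMPU, 60 °C; aqueous work-up
Reagents that add atoms: none
Why: Reductive bromine–lithium exchange on the lithium alkoxide of 8 gives the O,C-dilithio species 9, whose C3–Li adds 1,2 to the C4 carbonyl of 6 (closest known type: β-oxido organolithium additions to ketones giving 1,3-diols). On warming with t-BuOK/DMPU the C2 alkoxide of 10 displaces the ortho fluorine by addition–elimination (intramolecular SNAr etherification, the known flavan-forming closure), so the sequence is a formal [3+3] annulation. Ring C closes in the 6-exo mode at C8a. C2 keeps the configuration of 8 because neither of its bonds is broken (O1 is the nucleophile), and the new C4 carbinol centre forms as an epimer mixture that is erased in step 6. The needed selectivity is secured by the substrate: only the C2 alkoxide can reach C8a (the C4 alkoxide would need a four-membered ring), the ketone has no α-hydrogen to enolise, and carbonyl addition at −78 °C should outrun bromine–lithium exchange at C8 of the lower unit.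

Step 6
Reactants: 11 (2S,4RS)-7-(benzyloxy)-2-[4-(benzyloxy)phenyl]-4-[(2R,3S)-3,5,7-tris(benzyloxy)-2-[4-(benzyloxy)phenyl]-8-bromochroman-6-yl]chroman-4-ol
Product: 12 (2S)-7-(benzyloxy)-2-[4-(benzyloxy)phenyl]-4-[(2R,3S)-3,5,7-tris(benzyloxy)-2-[4-(benzyloxy)phenyl]-8-bromochroman-6-yl]-2H-chromene
Conditions: PPTS (10 mol%), 4 Å MS, toluene, 40 °C
Reagents that add atoms: none
Why: E1 dehydration of the tertiary bis-benzylic alcohol through the cation stabilised by rings A and D; only C3 carries β-hydrogens, so both C4 epimers should converge on the C3=C4 alkene, and the weak acid should leave the C2–O1 bond intact.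

Step 7
Reactants: 12 (2S)-7-(benzyloxy)-2-[4-(benzyloxy)phenyl]-4-[(2R,3S)-3,5,7-tris(benzyloxy)-2-[4-(benzyloxy)phenyl]-8-bromochroman-6-yl]-2H-chromene
Product: 14 (2R,3S,4S)-7-(benzyloxy)-2-[4-(benzyloxy)phenyl]-4-[(2R,3S)-3,5,7-tris(benzyloxy)-2-[4-(benzyloxy)phenyl]-8-bromochroman-6-yl]chroman-3-ol, via C3 alkylborane 13 (not isolated)
Conditions: BH3·THF (excess), THF, 0 °C → rt; then 3 M NaOH, 30% H2O2, 0 °C
Reagents that add atoms: hydrogen peroxide OO
Why: Hydroboration–oxidation; boron goes to C3 and hydrogen to the diaryl-substituted C4 by syn addition on the face anti to the C2 aryl, and oxidation with retention should give 3-OH trans to the C2 aryl and 4-H cis to 3-OH, i.e. the C4 aryl trans to 3-OH (2R,3S,4S).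

Step 8
Reactants: 14 (2R,3S,4S)-7-(benzyloxy)-2-[4-(benzyloxy)phenyl]-4-[(2R,3S)-3,5,7-tris(benzyloxy)-2-[4-(benzyloxy)phenyl]-8-bromochroman-6-yl]chroman-3-ol
Product: 15 guibourtinidol-(4α→6)-afzelechin (CNP0325116.1)
Conditions: H2 (1 atm), Pd(OH)2/C, Et3N (1.1 equiv), THF/MeOH, rt
Reagents that add atoms: none
Why: Catalytic hydrogenolysis should cleave the six benzyl ethers and the blocking C8–Br bond of the lower unit in one operation without touching a stereocentre.

Compound list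
1 | (+)-afzelechin, (2R,3S)-2-(4-hydroxyphenyl)chromane-3,5,7-triol | c1c(O)cc2c(c1O)C[C@H](O)[C@@H](c3ccc(O)cc3)O2 | starting material
2 | (2R,3S)-3,5,7-tris(benzyloxy)-2-[4-(benzyloxy)phenyl]chromane | c1c(OCc3ccccc3)cc2c(c1OCc4ccccc4)C[C@H](OCc5ccccc5)[C@@H](c6ccc(OCc7ccccc7)cc6)O2 | intermediate
3 | (2R,3S)-3,5,7-tris(benzyloxy)-2-[4-(benzyloxy)phenyl]-8-bromochromane | c1c(OCc3ccccc3)c(Br)c2c(c1OCc4ccccc4)C[C@H](OCc5ccccc5)[C@@H](c6ccc(OCc7ccccc7)cc6)O2 | intermediate
4 | 4-(benzyloxy)-2-fluorobenzoic acid | OC(=O)c1ccc(OCc2ccccc2)cc1F | starting material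
5 | 4-(benzyloxy)-2-fluorobenzoic trifluoroacetic anhydride (not isolated) | O=C(OC(=O)C(F)(F)F)c1ccc(OCc2ccccc2)cc1F | intermediate
6 | [4-(benzyloxy)-2-fluorophenyl][(2R,3S)-3,5,7-tris(benzyloxy)-2-[4-(benzyloxy)phenyl]-8-bromochroman-6-yl]methanone | O=C(c8ccc(OCc9ccccc9)cc8F)c1c(OCc3ccccc3)c(Br)c2c(c1OCc4ccccc4)C[C@H](OCc5ccccc5)[C@@H](c6ccc(OCc7ccccc7)cc6)O2 | intermediate
7 | 2-bromo-1-[4-(benzyloxy)phenyl]ethanone | O=C(CBr)c1ccc(OCc2ccccc2)cc1 | starting material
8 | (R)-2-bromo-1-[4-(benzyloxy)phenyl]ethanol | O[C@@H](CBr)c1ccc(OCc2ccccc2)cc1 | intermediate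
9 | O,C-dilithio derivative of 8, lithium 1-[4-(benzyloxy)phenyl]-2-lithioethoxide with the carbinol configuration of 8 (not isolated) | [Li]O[C@@H](C[Li])c1ccc(OCc2ccccc2)cc1 | intermediate
10 | acyclic dilithium 1,3-diolate from addition of 9 to 6, mixture at the new carbinol carbon (not isolated) | [Li]O[C@@H](CC(O[Li])(c8ccc(OCc9ccccc9)cc8F)c1c(OCc3ccccc3)c(Br)c2c(c1OCc4ccccc4)C[C@H](OCc5ccccc5)[C@@H](c6ccc(OCc7ccccc7)cc6)O2)c%10ccc(OCc%11ccccc%11)cc%10 | intermediate
11 | (2S,4RS)-7-(benzyloxy)-2-[4-(benzyloxy)phenyl]-4-[(2R,3S)-3,5,7-tris(benzyloxy)-2-[4-(benzyloxy)phenyl]-8-bromochroman-6-yl]chroman-4-ol | C(c1ccccc1)Oc2ccc(cc2)[C@H]3Oc4cc(OCc5ccccc5)ccc4C(O)(c6c(OCc7ccccc7)c(Br)c8c(c6OCc9ccccc9)C[C@H](OCc%10ccccc%10)[C@@H](c%11ccc(OCc%12ccccc%12)cc%11)O8)C3 | intermediate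
12 | (2S)-7-(benzyloxy)-2-[4-(benzyloxy)phenyl]-4-[(2R,3S)-3,5,7-tris(benzyloxy)-2-[4-(benzyloxy)phenyl]-8-bromochroman-6-yl]-2H-chromene | C(c1ccccc1)Oc2ccc(cc2)[C@H]3Oc4cc(OCc5ccccc5)ccc4C(c6c(OCc7ccccc7)c(Br)c8c(c6OCc9ccccc9)C[C@H](OCc%10ccccc%10)[C@@H](c%11ccc(OCc%12ccccc%12)cc%11)O8)=C3 | intermediate
13 | C3 alkylborane from 12, boron at C3 trans to the C2 aryl and cis to the new C4–H (not isolated) | C(c1ccccc1)Oc2ccc(cc2)[C@H]3Oc4cc(OCc5ccccc5)ccc4[C@@H](c6c(OCc7ccccc7)c(Br)c8c(c6OCc9ccccc9)C[C@H](OCc%10ccccc%10)[C@@H](c%11ccc(OCc%12ccccc%12)cc%11)O8)[C@@H]3B | intermediate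
14 | (2R,3S,4S)-7-(benzyloxy)-2-[4-(benzyloxy)phenyl]-4-[(2R,3S)-3,5,7-tris(benzyloxy)-2-[4-(benzyloxy)phenyl]-8-bromochroman-6-yl]chroman-3-ol | C(c1ccccc1)Oc2ccc(cc2)[C@H]3Oc4cc(OCc5ccccc5)ccc4[C@@H](c6c(OCc7ccccc7)c(Br)c8c(c6OCc9ccccc9)C[C@H](OCc%10ccccc%10)[C@@H](c%11ccc(OCc%12ccccc%12)cc%11)O8)[C@@H]3O | intermediate
15 | guibourtinidol-(4α→6)-afzelechin (CNP0325116.1), (2R,3S,4S)-2-(4-hydroxyphenyl)-4-[(2R,3S)-3,5,7-trihydroxy-2-(4-hydroxyphenyl)chroman-6-yl]chromane-3,7-diol | Oc1ccc([C@H]2Oc3cc(O)ccc3[C@@H](c3c(O)cc4c(c3O)C[C@H](O)[C@@H](c3ccc(O)cc3)O4)[C@@H]2O)cc1 | target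

Total step count: 8. Longest linear sequence: 7 steps (1 → 2 → 3 → 6 → 11 → 12 → 14 → 15; steps 1, 2, 3, 5, 6, 7, 8).

Steps most likely to fail

Step 5. The β-oxido organolithium may lose Li2O to give the styrene before it adds. It may also exchange with the C8 bromine of the lower unit instead of adding to the hindered carbonyl, or the fluoride displacement on the no longer activated ring may stall. The fallback forms the two bonds stepwise, the ether first while the ketone still activates ring A, and sets out from 8 and 6 and returns at 12. K2CO3 in MeOH closes 8 to the epoxide (R)-2-[4-(benzyloxy)phenyl]oxirane F1. Dimethylsulfonium methylide (Me3S+ I−, n-BuLi, THF) opens it at CH2 and loses Me2S to give the allylic alcohol (S)-1-[4-(benzyloxy)phenyl]prop-2-en-1-ol F2. Its sodium alkoxide (NaH, THF, 0 °C) displaces the ketone-activated fluorine of 6 to give the allylic aryl ether F3. OsO4 (cat.)/NaIO4 cleaves the vinyl group to the α-aryloxy aldehyde F4, which is used at once. Intramolecular McMurry coupling of the aldehyde with the diaryl ketone (TiCl3, Zn–Cu, DME, reflux, high dilution) should then give 12.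

Step 7. Addition of borane to the hindered trisubstituted alkene may be slow, or face and site selectivity may erode.

Step 3. Acid may cleave the benzyl ethers ortho to the new ketone or open the pyran ring of the lower unit, or conversion at the crowded C6 may be low. The fallback sets out from 3 and returns at 6. Vilsmeier–Haack formylation (POCl3, DMF, 60 °C) gives the 6-carbaldehyde F5. The aryl Grignard reagent from commercial 4-(benzyloxy)-1-bromo-2-fluorobenzene (i-PrMgCl·LiCl, THF, −15 °C) adds to give the benzhydrol F6. Oxidation with DMP (CH2Cl2, NaHCO3) gives 6.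

Further compounds
F1 | step 5 | (R)-2-[4-(benzyloxy)phenyl]oxirane | C1O[C@@H]1c2ccc(OCc3ccccc3)cc2
F2 | step 5 | (S)-1-[4-(benzyloxy)phenyl]prop-2-en-1-ol | O[C@@H](C=C)c1ccc(OCc2ccccc2)cc1
F3 | step 5 | [4-(benzyloxy)-2-{[(1S)-1-[4-(benzyloxy)phenyl]prop-2-en-1-yl]oxy}phenyl][(2R,3S)-3,5,7-tris(benzyloxy)-2-[4-(benzyloxy)phenyl]-8-bromochroman-6-yl]methanone | O=C(c1ccc(OCc2ccccc2)cc1O[C@@H](C=C)c3ccc(OCc4ccccc4)cc3)c5c(OCc6ccccc6)c(Br)c7c(c5OCc8ccccc8)C[C@H](OCc9ccccc9)[C@@H](c%10ccc(OCc%11ccccc%11)cc%10)O7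
F4 | step 5 | (2R)-2-[4-(benzyloxy)phenyl]-2-{5-(benzyloxy)-2-[(2R,3S)-3,5,7-tris(benzyloxy)-2-[4-(benzyloxy)phenyl]-8-bromochromane-6-carbonyl]phenoxy}acetaldehyde | O=C(c1ccc(OCc2ccccc2)cc1O[C@@H](C=O)c3ccc(OCc4ccccc4)cc3)c5c(OCc6ccccc6)c(Br)c7c(c5OCc8ccccc8)C[C@H](OCc9ccccc9)[C@@H](c%10ccc(OCc%11ccccc%11)cc%10)O7
F5 | step 3 | (2R,3S)-3,5,7-tris(benzyloxy)-2-[4-(benzyloxy)phenyl]-8-bromochromane-6-carbaldehyde | O=Cc1c(OCc3ccccc3)c(Br)c2c(c1OCc4ccccc4)C[C@H](OCc5ccccc5)[C@@H](c6ccc(OCc7ccccc7)cc6)O2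
F6 | step 3 | [4-(benzyloxy)-2-fluorophenyl][(2R,3S)-3,5,7-tris(benzyloxy)-2-[4-(benzyloxy)phenyl]-8-bromochroman-6-yl]methanol, carbinol epimers | OC(c8ccc(OCc9ccccc9)cc8F)c1c(OCc3ccccc3)c(Br)c2c(c1OCc4ccccc4)C[C@H](OCc5ccccc5)[C@@H](c6ccc(OCc7ccccc7)cc6)O2
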